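**Retrosynthetic overview**

1. Numbering: ring A is the methoxy ring, C1 (OMe), C2 (Br), C3 (H), C4 (Br), C5 (H), C6 (bridging O). Ring B is the hydroxy ring, C1' (bridging O), C2' (Br), C3' (H), C4' (Br), C5' (Br), C6' (OH).
2. Feature used: in ring A the triad H–C3, Br–C4, H–C5 is a mirror-symmetric three-carbon unit at the oxidation level of a 1,3-dialdehyde, and C6–C1–C2 maps onto the CH2–C(=O)–CH3 of an aryloxyacetone whose carbonyl oxygen ends as the oxygen on C1.
3. Key disconnection: bonds C5–C6 and C2–C3 of ring A, leading back to bromomalonaldehyde and 1-[2-(benzyloxy)-4,6-dibromophenoxy]propan-2-one. The crowded O–C1' ether bond is thereby traced to a simple O-alkylation of a phenol with chloroacetone.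
4. Late disconnections, in retro order: C5'–Br (ortho bromination of the ring B phenol), O–benzyl on C6', O–CH3 on C1, C2–Br.
5. Ring order: ring B is bought as 2-(benzyloxy)phenol and dibrominated; ring A is the only ring built, in step 3.

Key step: step 3

Remark on the chemistry: the target has no stereocenter and the diaryl ether axis is taken as freely rotating, so no stereochemical control is needed.

**Route**

Step 1
Reactants: 1 2-(benzyloxy)phenol
Product: 2 2-(benzyloxy)-4,6-dibromophenol
Conditions: NBS (2.1 equiv), i-Pr2NH (0.2 equiv), CH2Cl2, 0 °C to rt, dark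
Reagents that add atoms: N-bromosuccinimide, O=C1CCC(=O)N1Br
Why: Amine-mediated electrophilic aromatic bromination, in which the N-bromoamine is delivered through the phenolic OH, should brominate first ortho and then para to the free hydroxyl, which outranks the benzyloxy group as a director, so the positions ortho and para to OBn stay free.

Step 2
Reactants: 2 2-(benzyloxy)-4,6-dibromophenol; 3 chloroacetone
Product: 4 1-[2-(benzyloxy)-4,6-dibromophenoxy]propan-2-one
Conditions: K2CO3 (1.5 equiv), KI (0.1 equiv), acetone, reflux
Reagents that add atoms: none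
Why: Williamson ether synthesis with Finkelstein activation by iodide; the phenoxide is flanked by Br and OBn but the alpha-chloroketone is a very reactive SN2 electrophile, and the hindered O–C1' linkage is thus made as an O–C(sp3) bond.

Step 3
Reactants: 4 1-[2-(benzyloxy)-4,6-dibromophenoxy]propan-2-one; 5 bromomalonaldehyde
Product: 7 2-[2-(benzyloxy)-4,6-dibromophenoxy]-4-bromophenol, via open-chain dienone enol 6 (not isolated)
Conditions: 5 (1.3 equiv), NaOH (3 equiv), EtOH/THF/H2O, 0 °C to rt, then 50 °C; then 1 M HCl
Reagents that add atoms: none
Why: Proposed new method: hydroxide forms the enolate of 4 at the OCH2 carbon, the more acidic alpha position, which adds to one formyl group of 5 and loses water to give open-chain dienone 6 (bond C5–C6); the acetyl CH3 is then enolized and attacks the remaining formyl group (bond C2–C3), and a second dehydration with tautomerization gives the ring A phenolate. The closest known reaction type is the alkali-mediated condensation of sodium nitromalonaldehyde with ketones enolizable on both sides, which gives 4-nitrophenols, together with the related benzannulation of ketones with 2-substituted vinamidinium salts. Ring A, the only ring formed, closes by a favoured 6-(enolendo)-exo-trig aldol addition, and no stereocenter is created. The step needs both alpha carbons of one ketone to react with the same dialdehyde rather than forming oligomers, and this is secured by the intramolecular six-membered closure and by the irreversible aromatization; because the C3–C4–C5 unit is symmetrical, the order in which the two alpha carbons react is irrelevant and only the 2-aryloxy-4-bromo pattern can result. The bromo dialdehyde sits as its enolate and is a weaker electrophile than the nitro compound, since bromine stabilizes that anion only inductively, but the aryloxy group raises the acidity of the OCH2 position, and in the enolate the C–Br bond is vinylic and should resist displacement.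

Step 4
Reactants: 7 2-[2-(benzyloxy)-4,6-dibromophenoxy]-4-bromophenol
Product: 8 2,4-dibromo-6-[2-(benzyloxy)-4,6-dibromophenoxy]phenol
Conditions: NBS (1.05 equiv), i-Pr2NH (0.1 equiv), CH2Cl2, 0 °C
Reagents that add atoms: N-bromosuccinimide, O=C1CCC(=O)N1Br
Why: Electrophilic aromatic bromination of the ring A phenol, whose para position (C4) and one ortho position (C6) are occupied, so C2 is the only activated site; ring B carries only ether oxygens and two bromines and should be much less reactive.

Step 5
Reactants: 8 2,4-dibromo-6-[2-(benzyloxy)-4,6-dibromophenoxy]phenol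
Product: 9 1-(benzyloxy)-3,5-dibromo-2-(3,5-dibromo-2-methoxyphenoxy)benzene
Conditions: MeI (1.5 equiv), K2CO3 (2 equiv), DMF, rt
Reagents that add atoms: iodomethane, CI
Why: Williamson O-methylation of the acidic 2,6-disubstituted phenoxide with the unhindered electrophile iodomethane; no other nucleophilic site is present.

Step 6
Reactants: 9 1-(benzyloxy)-3,5-dibromo-2-(3,5-dibromo-2-methoxyphenoxy)benzene
Product: 10 3,5-dibromo-2-(3,5-dibromo-2-methoxyphenoxy)phenol
Conditions: BCl3 (3 equiv), pentamethylbenzene (3 equiv), CH2Cl2, −78 °C; then H2O
Reagents that add atoms: none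
Why: Lewis-acid debenzylation with BCl3 and pentamethylbenzene as a non-basic benzyl cation scavenger, which at −78 °C should cleave the benzyl aryl ether while sparing the methyl ether, the diaryl ether and the C–Br bonds that hydrogenolysis would attack.

Step 7
Reactants: 10 3,5-dibromo-2-(3,5-dibromo-2-methoxyphenoxy)phenol
Product: 11 2,3,5-tribromo-6-(3,5-dibromo-2-methoxyphenoxy)phenol (target)
Conditions: NBS (1.0 equiv), i-Pr2NH (0.1 equiv), CH2Cl2, −20 to 0 °C
Reagents that add atoms: N-bromosuccinimide, O=C1CCC(=O)N1Br
Why: Amine-mediated ortho-selective electrophilic bromination of a phenol, in which the N-bromoamine is guided by the ring B hydroxyl to its one free ortho position C5', while the para position C3' is shielded by two flanking bromines and ring A has no free hydroxyl.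

**Compound list**

1 | 2-(benzyloxy)phenol | Oc1ccccc1OCc1ccccc1 | starting material
2 | 2-(benzyloxy)-4,6-dibromophenol | Oc1c(Br)cc(Br)cc1OCc1ccccc1 | intermediate
3 | chloroacetone | CC(=O)CCl | starting material
4 | 1-[2-(benzyloxy)-4,6-dibromophenoxy]propan-2-one | CC(=O)COc1c(Br)cc(Br)cc1OCc1ccccc1 | intermediate
5 | bromomalonaldehyde | O=CC(Br)C=O | starting material
6 | (3E,5Z)-3-[2-(benzyloxy)-4,6-dibromophenoxy]-5-bromo-6-hydroxyhexa-3,5-dien-2-one (drawn as the neutral enol; present in the flask as its delocalized sodium enolate, not isolated) | CC(=O)/C(Oc1c(Br)cc(Br)cc1OCc1ccccc1)=C\C(Br)=C\O | intermediate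
7 | 2-[2-(benzyloxy)-4,6-dibromophenoxy]-4-bromophenol | Oc1ccc(Br)cc1Oc1c(Br)cc(Br)cc1OCc1ccccc1 | intermediate
8 | 2,4-dibromo-6-[2-(benzyloxy)-4,6-dibromophenoxy]phenol | Oc1c(Br)cc(Br)cc1Oc1c(Br)cc(Br)cc1OCc1ccccc1 | intermediate
9 | 1-(benzyloxy)-3,5-dibromo-2-(3,5-dibromo-2-methoxyphenoxy)benzene | COc1c(Br)cc(Br)cc1Oc1c(Br)cc(Br)cc1OCc1ccccc1 | intermediate
10 | 3,5-dibromo-2-(3,5-dibromo-2-methoxyphenoxy)phenol | COc1c(Br)cc(Br)cc1Oc1c(Br)cc(Br)cc1O | intermediate
11 | 2,3,5-tribromo-6-(3,5-dibromo-2-methoxyphenoxy)phenol | COc1c(Br)cc(Br)cc1Oc1c(Br)cc(Br)c(Br)c1O | target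

**Step count**

Total steps: 7. Longest linear sequence: 7 steps, from 1 to 11.

**Steps most likely to fail**

Step 3 (key step). The ketone enolate may add too slowly to the bromomalonaldehyde anion, so that self-aldol of the ketone or breakdown of the dialdehyde takes over. The sequence may also stall at the open-chain stage or continue intermolecularly to oligomers.

The fallback uses known chemistry, sets out from compound 2 and comes back at compound 7:
- Nucleophilic aromatic substitution of 2 on 4-bromo-2-fluorobenzaldehyde (O=Cc1ccc(Br)cc1F; K2CO3, DMA, 110 °C) should give 2-[2-(benzyloxy)-4,6-dibromophenoxy]-4-bromobenzaldehyde F1. The fluorine ortho to the formyl group is displaced far faster than the para bromine.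
- Baeyer–Villiger oxidation with mCPBA in CH2Cl2, with aryl migration assisted by the ortho aryloxy group, should give 2-[2-(benzyloxy)-4,6-dibromophenoxy]-4-bromophenyl formate F2.
- Methanolysis (K2CO3, MeOH, rt) should give 7.

Step 7. Bromination para to the ring B hydroxyl (C3') may compete with the wanted ortho attack at C5', and a second bromination may follow the first.

The fallback sets out from compound 10 and comes back at compound 11:
- Carbamoylation (Me2NCOCl, K2CO3, MeCN, reflux) should give 3,5-dibromo-2-(3,5-dibromo-2-methoxyphenoxy)phenyl dimethylcarbamate F3.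
- Carbamate-directed ortho C–H bromination catalysed by palladium diacetate (Pd(OAc)2 10 mol %, NBS, TsOH, DCE, 70 °C) can only reach C5', the one free position ortho to the directing group. It should give 2,3,5-tribromo-6-(3,5-dibromo-2-methoxyphenoxy)phenyl dimethylcarbamate F4.
- Hydrolysis (KOH, EtOH/H2O, reflux; then acid) should give 11.

Step 6. The methyl ether, which is crowded and next to a second ether oxygen, may be lost along with the benzyl ether, or the benzyl cation may re-alkylate the freed ring.

The fallback replaces Lewis-acid cleavage by oxidative removal, sets out from compound 9 and comes back at compound 10: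
- Wohl–Ziegler bromination of the benzylic CH2 (NBS 1.05 equiv, AIBN cat., PhCF3, 80 °C) should give racemic 1-[bromo(phenyl)methoxy]-3,5-dibromo-2-(3,5-dibromo-2-methoxyphenoxy)benzene F5, used crude.
- Hydrolysis of this alpha-bromo ether (aq NaHCO3, THF, rt) should give 10 and benzaldehyde, with the methyl ether untouched.

**Further compounds**

F1 | step 3 | 2-[2-(benzyloxy)-4,6-dibromophenoxy]-4-bromobenzaldehyde | O=Cc1ccc(Br)cc1Oc1c(Br)cc(Br)cc1OCc1ccccc1
F2 | step 3 | 2-[2-(benzyloxy)-4,6-dibromophenoxy]-4-bromophenyl formate | O=COc1ccc(Br)cc1Oc1c(Br)cc(Br)cc1OCc1ccccc1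
F3 | step 7 | 3,5-dibromo-2-(3,5-dibromo-2-methoxyphenoxy)phenyl dimethylcarbamate | COc1c(Br)cc(Br)cc1Oc1c(Br)cc(Br)cc1OC(=O)N(C)C
F4 | step 7 | 2,3,5-tribromo-6-(3,5-dibromo-2-methoxyphenoxy)phenyl dimethylcarbamate | COc1c(Br)cc(Br)cc1Oc1c(Br)cc(Br)c(Br)c1OC(=O)N(C)C
F5 | step 6 | 1-[bromo(phenyl)methoxy]-3,5-dibromo-2-(3,5-dibromo-2-methoxyphenoxy)benzene (racemic) | COc1c(Br)cc(Br)cc1Oc1c(Br)cc(Br)cc1OC(Br)c1ccccc1
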